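The readings stem from a simulated flask on assumed constants, and the scatter is random.

Thursday's readings rose by 8 percentage points of target for each tenfold of time, and this tenfold gain was the number I reasoned with.

| setting | Thursday's | Sunday's | flask |
|---|---|---|---|
| starting material | 0.20 M | 0.30 M | 0.20 M |
| free enzyme | 0.01 mol% | 0.01 mol% | 0.01 mol% |
| temperature | 37 °C | 22 °C | 37 °C |
| remark | the very flask that is asked about, followed so far | run made earlier |  |
| time |  |  | 2.0 h |

| run | time / min | target / % |
|---|---|---|
| Thursday's | 12.0 | 10.7 |
| Thursday's | 30.0 | 15.1 |
| Thursday's | 60.0 | 17.5 |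
| Thursday's | 90.0 | 18.9 |
| Sunday's | 30.0 | 6.3 |
| Sunday's | 60.0 | 6.3 |
| Sunday's | 120 | 8.4 |

(standard deviation of a reading: 0.5 percentage points)

- maple: at 2.0 h add free enzyme, 50.0% of the amount charged, then wait 4.0 h
- oak: change nothing and wait 4.0 h more
- ash: at 2.0 h take out 90% of the target then present, then wait 4.0 h

- removed target is counted in
- additions bring no volume worth counting

- target, in percent of the starting material first charged, at 2.0 h
- which option adds most target ("none" when 2 percentage points or less is all one gets) (maple / oak / ash / none)
- target present, with what was taken out counted in, in percent of the starting material first charged, after maple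
- target present, with what was taken out counted in, in percent of the starting material first charged, after oak

With one fixed rate constant, equal stretches of time take equal shares of what remains, and the curve flattens fast. Thursday's readings instead rose by about the same for each equal factor of time: 8 points per tenfold from 30.0 min to 60.0 min, and 8 points from there to 90.0 min. The slope from the outer two readings carries a scatter of 1.5 points. A rate falling as one over time suggested to me that working enzyme destroys itself in pairs (second-order deactivation). If so, loading and time count as their product. Sunday's flask ran colder and stronger, so I did not carry its readings over.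

Going on along the logarithm from the last reading, I expected 19.9% at 2.0 h and 23.7% after oak. Maple's dose is 50.0% of the charge, so in 4.0 h it should do what the whole charge did in 2.00 h, and that makes a second 19.9%, for 39.8%. I held this to be high, since the dose meets less starting material, about 80.1% of the charge. Ash adds no enzyme, so I put it near oak, and I chose maple, whose gain is far more than oak's.

The forecast gave 19.8%, 21.5% after oak and 29% after maple, the last lower than my figure, and also chose maple, as “Fresh enzyme should restart conversion”.

The flask gave 19.9%, 23.5% after oak and 36.5% after maple; the gains were 17 points for maple, 3.6 points for oak and 4.2 points for ash, so maple won.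

    starting material + free enzyme ⇌ complex (K = 13.0 M⁻¹, k = 1300 M⁻¹ s⁻¹, Ea = 43.0 kJ mol⁻¹, ΔH = −18.0 kJ mol⁻¹)
    complex ⇌ free enzyme + target (K = 0.420 M, k = 13.0 s⁻¹, Ea = 59.0 kJ mol⁻¹, ΔH = −26.0 kJ mol⁻¹)
    target + free enzyme ⇌ isomer of the product + free enzyme, rate k3*[free enzyme]*[target] forward; the back reaction follows from the equilibrium constant (K = 3.90, k = 59.0 M⁻¹ s⁻¹, Ea = 42.0 kJ mol⁻¹, ΔH = −80.0 kJ mol⁻¹)
    2 complex → spent catalyst (k = 1100 M⁻¹ s⁻¹, Ea = 40.0 kJ mol⁻¹)
    free enzyme → unfolded enzyme (k = 4.80 × 10⁻⁵ s⁻¹, Ea = 250 kJ mol⁻¹)
    (constants at 37 °C)

In Thursday's flask the step from complex to free enzyme and target had 69% of its turnover up to 2.0 h behind it by 0.400 h. Meanwhile complex fell from 4.27% of the catalyst at 0.200 h to 0.441% at 2.00 h, spent catalyst rose from 93.4% to 98.9%, and 79.1% of the starting material stayed free. My maple figure stood 3.3 points above the flask.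

For the same flask read at 8.0 h, going on from the last reading along the logarithm at 8 points per decade of time gives 24.7%. The computed result is 24.3%.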